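## Retrosynthetic overview

- **Feature:** the target is a hydroazulene. Its five-membered ring (C1–C5) and seven-membered ring (C1, C5–C10) share the C1–C5 bond, C1–H sits next to C10–H(CH3), and C5 is sp2. Replacing the C1–C5 bond by a C5–C10 bond redraws the core as a decalin, namely a 4-methyl cross-conjugated cyclohexadienone.
- **Late disconnections:** three O–CH3 bonds, two aryl–CHO bonds (lithiation/DMF), C11–OH (hydration of an isopropenyl group), and C3–O and C10–O (radical deoxygenations).
- **C4–C1′ bond:** C4 acts as the enolate carbon of the hydroazulen-3-one and adds to an o-quinone methide. The enolate is released reductively from the 4β,5β-epoxide, because deprotonation could also remove H-1 or H-2. Anti elimination of the 5β-OH then places the alkene at C5=C6.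
- **Ring order:** ring B comes with dihydrocarvone and six-membered ring A is built by Robinson annulation. One photochemical step then contracts ring A to five members and enlarges ring B to seven. The arene is bought.

Key step: step 4

**Remark on numbering and descriptors.** Guaiane numbering is used throughout, and the eudesmane numbers before step 4 denote the same atoms. C1′ is the benzylic carbon. The descriptors α and β refer to the drawing with the five-membered ring on the left and C1 above C5. In that drawing the target has H-1 β, H-10 β (10-CH3 α), the C7 side chain β, and at C4 the carbon C1′ β and CH3 α. This corresponds to 1R,4R,7R,10R,1′R.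

**Assumption.** Commercial (+)-dihydrocarvone contains some C2 epimer. Both epimers give the same enolate in step 1, so this has no effect.

## Route

Step 1
Reactants: 1 (+)-dihydrocarvone; 2 ethyl vinyl ketone
Product: 4 cis-fused ketol 5α-hydroxy-10-epi-eudesm-11-en-3-one, via Michael adduct 3 (not isolated)
Conditions: KOH (0.2 equiv), EtOH–Et2O, −10 to 0 °C; crystallisation
Reagents that add atoms: none
Why: Base-catalysed Michael addition followed by intramolecular aldol addition (first half of the Robinson annulation): the more substituted enolate of 1 is alkylated axially, on the face cis to the equatorial isopropenyl group, so the C10 methyl group ends trans to the C7 substituent, and crystallisation of the ketol removes the minor C10 epimer.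

Step 2
Reactants: 4 cis-fused ketol
Product: 5 10-epi-α-cyperone
Conditions: 10% aq. KOH–EtOH, reflux
Reagents that add atoms: none
Why: E1cB dehydration of the β-hydroxy ketone, the second half of the Robinson annulation: the stereocentres C4 and C5 disappear while C7 and the quaternary C10 cannot epimerise.

Step 3
Reactants: 5 10-epi-α-cyperone
Product: 6 10-epi-1,2-dehydro-α-cyperone
Conditions: DDQ (1.3 equiv), dioxane, reflux
Reagents that add atoms: none
Why: DDQ dehydrogenation of a 4-en-3-one under neutral conditions: enolisation toward C2 and hydride loss from C1 give the cross-conjugated 1,4-dien-3-one, and the isolated isopropenyl group offers no activated hydride.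

Step 4
Reactants: 6 10-epi-1,2-dehydro-α-cyperone
Product: 9 10β-hydroxy-1βH-guaia-4,11-dien-3-one, via oxyallyl zwitterion 7 (not isolated), via cyclopentadienol 8 (not isolated)
Conditions: hν (medium-pressure Hg lamp, Pyrex), AcOH–H2O 1:1 (0.01 M), N2, 15 °C, stopped when 6 is consumed
Reagents that add atoms: water, O
Why: Excitation of the cross-conjugated dienone and intersystem crossing lead to bonding between the two β-carbons C1 and C5, and electron demotion gives the bicyclo[3.1.0]hexane oxyallyl zwitterion 7, in which C1, C5 and C10 form a cyclopropane. Acetic acid protonates the oxygen, water attacks C10 from the side opposite to C5, the C5–C10 bond breaks toward the cationic terminus C4, and the cyclopentadienol 8 so formed ketonises at C2 to 9; this is the type A dienone photorearrangement run in protic acid, the santonin-to-isophotosantonic-lactone reaction type. The five-membered ring is closed by the C1–C5 bond (a transannular β,β′-closure inside ring A that first appears as the three-membered ring), whereas the seven-membered ring is not cyclised end to end but grows out of ring B by one atom (C1) when the bond shared with the cyclopropane is cut. C1 is controlled by the quaternary centre C10: ring B holds C9 cis to C6 on the cyclopropane, so C10 can only tip to the α face that carries its methyl group, and H-1 is left β. C10 is controlled by the SN2-like opening with inversion, which puts OH β (cis to H-1) and leaves CH3 α, trans to the C7 isopropenyl group. The step needs C5–C10 rather than C1–C10 cleavage (hydroazulenone, not spiro ketone) and an untouched side-chain alkene: the C4 methyl group localises the positive charge at C4, next to the C5–C10 bond, and the isopropenyl group is neither conjugated nor within reach of the short-lived excited state.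

Step 5
Reactants: 9 10β-hydroxy-1βH-guaia-4,11-dien-3-one
Product: 10 10β-(methoxyoxalyloxy)-1βH-guaia-4,11-dien-3-one
Conditions: ClCOCO2Me (2 equiv), DMAP (0.2 equiv), pyridine–CH2Cl2, 0 °C
Reagents that add atoms: methyl oxalyl chloride, COC(=O)C(=O)Cl
Why: Nucleophile-catalysed O-acylation: the very electrophilic acid chloride esterifies even the tertiary 10β-alcohol, and the low temperature avoids vinylogous E1cB loss of the ester across C1–C10.

Step 6
Reactants: 10 10β-(methoxyoxalyloxy)-1βH-guaia-4,11-dien-3-one
Product: 11 1βH,10βH-guaia-4,11-dien-3-one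
Conditions: Bu3SnH (3 equiv, 0.3 M), AIBN (0.2 equiv), toluene, reflux
Reagents that add atoms: none
Why: Barton–McCombie-type radical deoxygenation of a tertiary methyl oxalate: the planar C10 radical has one lobe buried under ring A and the other open on the β side next to H-1, so Bu3SnH should deliver hydrogen there (H-10 β, CH3 α), and the high stannane concentration outruns three-membered ring closure of the radical onto C5.

Step 7
Reactants: 11 1βH,10βH-guaia-4,11-dien-3-one
Product: 12 4β,5β-epoxy-1βH,10βH-guai-11-en-3-one
Conditions: 30% H2O2, NaOH (0.3 equiv), MeOH, 0 °C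
Reagents that add atoms: hydrogen peroxide, OO
Why: Weitz–Scheffer epoxidation: hydroperoxide adds to C5 from the β face, the side of H-1, because C10 and the rest of the seven-membered ring hang below ring A, ring closure gives the cis-fused 4β,5β-epoxide, and the unactivated isopropenyl group does not react with a nucleophilic oxidant.

Step 8
Reactants: 13 2-hydroxy-4,6-dimethoxybenzaldehyde
Product: 14 tert-butyl 2-formyl-3,5-dimethoxyphenyl carbonate
Conditions: Boc2O (1.1 equiv), i-Pr2NEt, DMAP (5 mol%), CH2Cl2, rt
Reagents that add atoms: di-tert-butyl dicarbonate, CC(C)(C)OC(=O)OC(=O)OC(C)(C)C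
Why: Carbonate formation (O-acylation under DMAP catalysis): the Boc group masks the phenol now and in step 9 migrates to the benzylic alkoxide, where it becomes the leaving group that releases the methide.

Step 9
Reactants: 12 4β,5β-epoxy-1βH,10βH-guai-11-en-3-one; 14 tert-butyl 2-formyl-3,5-dimethoxyphenyl carbonate; 15 isobutylmagnesium bromide
Product: 19 4β-[1-(2-hydroxy-4,6-dimethoxyphenyl)-3-methylbutyl]-5β-hydroxy-1βH,10βH-guai-11-en-3-one (C1′ as in the target), via samarium enolate 16 (not isolated), via aryloxide carbonate 17 (not isolated), via o-quinone methide 18 (not isolated)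
Conditions: 12, SmI2 (2.0 equiv), THF, −78 °C; then premixed 14 + 15 (1.05 equiv, THF, −78 °C) by cannula; −78 → −20 °C; H2O
Reagents that add atoms: none
Why: Proposed new method: two-electron reduction of the α,β-epoxy ketone by SmI2 cleaves C4–O and gives, without any deprotonation, only the C3=C4 enolate 16, so H-1, H-2 and H-6 never come into play; addition of 15 to 14, carbonate migration to the benzylic oxygen and loss of tert-butyl carbonate from 17 release the methide 18, a Michael acceptor that re-aromatises when C4 attacks it; attack on the convex β face of the cis-fused bicycle, guided by the trivalent samarium on the 5β-alkoxide that binds the methide oxygen, places C1′ β at C4, and with the E-methide, the aryl ring anti to C3 and the isobutyl group over the open sector between C3–O and CH3, it should give the C1′ configuration of the target; the closest known reaction types are the SmI2-mediated reductive aldol reaction of α,β-epoxy ketones and the Michael addition of enolates to o-quinone methides released from O-Boc salicylaldehydes by Grignard reagents.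

Step 10
Reactants: 19 phenolic β-hydroxy ketone
Product: 20 4β-[1-(2,4,6-trimethoxyphenyl)-3-methylbutyl]-5β-hydroxy-1βH,10βH-guai-11-en-3-one
Conditions: MeI (3 equiv), K2CO3, acetone, rt
Reagents that add atoms: iodomethane, CI
Why: Williamson ether synthesis: only the phenol is ionised by K2CO3, and capping it shuts off both hemiketal formation at C3 and retro-Michael cleavage of the new C4–C1′ bond.

Step 11
Reactants: 20 trimethoxyaryl β-hydroxy ketone
Product: 21 4β-[1-(2,4,6-trimethoxyphenyl)-3-methylbutyl]-1βH,10βH-guaia-5,11-dien-3-one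
Conditions: SOCl2 (2 equiv), pyridine, −30 → 0 °C
Reagents that add atoms: none
Why: E2 dehydration through the chlorosulfite: a hydrogen anti to the 5β-oxygen is required, C4 has none and H-1 is syn (β), so only H-6α can leave and the alkene forms at C5=C6 without touching a stereocentre.

Step 12
Reactants: 21 β,γ-unsaturated ketone
Product: 22 4β-[1-(2,4,6-trimethoxyphenyl)-3-methylbutyl]-1βH,10βH-guaia-5,11-dien-3β-ol
Conditions: LiAlH4, Et2O, 0 °C
Reagents that add atoms: none
Why: Hydride reduction of the hindered cyclopentanone: LiAlH4 should attack C3 from the α face, away from the C4 β-substituent, and the configuration of the new carbinol centre is irrelevant since it is removed in step 14.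

Step 13
Reactants: 22 guaia-5,11-dien-3β-ol
Product: 24 O-(guaia-5,11-dien-3β-yl) S-methyl xanthate, via sodium xanthate 23 (not isolated)
Conditions: NaH, imidazole (cat.), THF, 0 °C; CS2; MeI, rt
Reagents that add atoms: carbon disulfide, S=C=S; iodomethane, CI
Why: Xanthate formation (first half of the Barton–McCombie deoxygenation): the small electrophile CS2 reaches even the neopentyl-type alkoxide, and no other acidic group is present.

Step 14
Reactants: 24 S-methyl xanthate
Product: 25 4β-[1-(2,4,6-trimethoxyphenyl)-3-methylbutyl]-1βH,10βH-guaia-5,11-diene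
Conditions: Bu3SnH (3 equiv, 0.2 M), AIBN (0.2 equiv), toluene, reflux
Reagents that add atoms: none
Why: Barton–McCombie deoxygenation: the secondary C3 radical is reduced by Bu3SnH faster than it can expel the benzylic C1′ radical by β-scission, closure onto C5=C6 would need a bicyclo[2.1.0]pentane, and no stereocentre is touched.

Step 15
Reactants: 25 guaia-5,11-diene
Product: 26 4β-[1-(2,4,6-trimethoxyphenyl)-3-methylbutyl]-1βH,10βH-guai-5-en-11-ol
Conditions: Co(acac)2 (20 mol%), PhSiH3 (4 equiv), O2 (1 atm), THF, rt
Reagents that add atoms: dioxygen, O=O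
Why: Mukaiyama hydration (cobalt hydride hydrogen-atom transfer, O2 capture, reduction of the peroxide): the terminal 1,1-disubstituted alkene accepts the hydrogen atom at C12 far faster than the trisubstituted C5=C6 bond shielded by quaternary C4, giving the Markovnikov tertiary alcohol without touching C7.

Step 16
Reactants: 26 guai-5-en-11-ol
Product: 28 tri-O-methyl ether of the target (3,5-diformyl-2,4,6-trimethoxyphenyl compound), via lithium hemiaminal 27 (not isolated)
Conditions: n-BuLi (2.2 equiv), TMEDA, THF, 0 °C; DMF (1.0 equiv); n-BuLi (1.5 equiv), 0 °C → rt; DMF (3 equiv); H2O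
Reagents that add atoms: N,N-dimethylformamide, CN(C)C=O
Why: Directed ortho-metalation and formylation carried out twice in one flask: each remaining aryl C–H lies between two methoxy groups, and the tetrahedral DMF adduct 27 serves as an α-amino alkoxide that protects the first formyl group during the second lithiation.

Step 17
Reactants: 28 tri-O-methyl ether of the target
Product: 29 target CNP0281883.1
Conditions: NaSEt (10 equiv), DMF, 110 °C; then cold 1 M HCl
Reagents that add atoms: none
Why: Nucleophilic (SN2) demethylation of aryl methyl ethers by thiolate: every methoxy group is ortho or para to a formyl group so each phenoxide is a good leaving group, and the basic medium spares the tertiary alcohol and the C5=C6 alkene that Lewis or Brønsted acids would ionise or cyclise onto the phenol.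

## Compound list

1 | (+)-dihydrocarvone, (2R,5R)-2-methyl-5-(prop-1-en-2-yl)cyclohexanone | C[C@@H]1CC[C@@H](C(C)=C)CC1=O | starting material
2 | ethyl vinyl ketone | CCC(=O)C=C | starting material
3 | Michael adduct, (2R,5R)-2-methyl-2-(3-oxopentyl)-5-(prop-1-en-2-yl)cyclohexanone | CCC(=O)CC[C@@]1(C)CC[C@@H](C(C)=C)CC1=O | intermediate
4 | cis-fused ketol, 5α-hydroxy-10-epi-eudesm-11-en-3-one (4-CH3 β, 5-OH α, 10-CH3 α, 7-isopropenyl β) | C[C@H]1C(=O)CC[C@@]2(C)CC[C@@H](C(C)=C)C[C@@]12O | intermediate
5 | 10-epi-α-cyperone, 10-epi-eudesma-4,11-dien-3-one (10-CH3 α, 7-isopropenyl β) | CC1=C2C[C@H](C(C)=C)CC[C@]2(C)CCC1=O | intermediate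
6 | 10-epi-1,2-dehydro-α-cyperone, 10-epi-eudesma-1,4,11-trien-3-one | CC1=C2C[C@H](C(C)=C)CC[C@]2(C)C=CC1=O | intermediate
7 | oxyallyl zwitterion (cyclopropane C1–C5–C10 on the α face of the five-membered ring, H-1 β) | C[C+]1C([O-])=C[C@@H]2[C@@]3(C)CC[C@@H](C(C)=C)C[C@@]123 | intermediate
8 | cyclopentadienol, 1βH-guaia-2,4,11-triene-3,10β-diol | CC1=C2C[C@H](C(C)=C)CC[C@](C)(O)[C@H]2C=C1O | intermediate
9 | 10β-hydroxy-1βH-guaia-4,11-dien-3-one (10-CH3 α, 7-isopropenyl β) | CC1=C2C[C@H](C(C)=C)CC[C@](C)(O)[C@H]2CC1=O | intermediate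
10 | 10β-(methoxyoxalyloxy)-1βH-guaia-4,11-dien-3-one | CC1=C2C[C@H](C(C)=C)CC[C@](C)(OC(=O)C(=O)OC)[C@H]2CC1=O | intermediate
11 | 1βH,10βH-guaia-4,11-dien-3-one (10-CH3 α) | CC1=C2C[C@H](C(C)=C)CC[C@@H](C)[C@H]2CC1=O | intermediate
12 | 4β,5β-epoxy-1βH,10βH-guai-11-en-3-one | C[C@@]12O[C@@]13C[C@H](C(C)=C)CC[C@@H](C)[C@H]3CC2=O | intermediate
13 | 2-hydroxy-4,6-dimethoxybenzaldehyde | COc1cc(O)c(C=O)c(OC)c1 | starting material
14 | tert-butyl 2-formyl-3,5-dimethoxyphenyl carbonate | COc1cc(OC(=O)OC(C)(C)C)c(C=O)c(OC)c1 | intermediate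
15 | isobutylmagnesium bromide | CC(C)C[Mg]Br | starting material
16 | samarium enolate, 3,5β-bis(diiodosamariooxy)-1βH,10βH-guaia-3,11-diene | CC1=C(O[Sm](I)I)C[C@@H]2[C@H](C)CC[C@@H](C(C)=C)C[C@]12O[Sm](I)I | intermediate
17 | aryloxide carbonate, bromomagnesium 2-[1-(tert-butoxycarbonyloxy)-3-methylbutyl]-3,5-dimethoxyphenoxide (racemic) | CC(C)CC(OC(=O)OC(C)(C)C)c1c(O[Mg]Br)cc(OC)cc1OC | intermediate
18 | o-quinone methide, (6E)-3,5-dimethoxy-6-(3-methylbutylidene)cyclohexa-2,4-dien-1-one | CC(C)C/C=C1/C(=O)C=C(OC)C=C1OC | intermediate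
19 | 4β-[1-(2-hydroxy-4,6-dimethoxyphenyl)-3-methylbutyl]-5β-hydroxy-1βH,10βH-guai-11-en-3-one (4-CH3 α, C1′ as in the target) | CC(C)C[C@@H](c1c(O)cc(OC)cc1OC)[C@@]1(C)C(=O)C[C@H]2[C@]1(O)C[C@H](C(C)=C)CC[C@H]2C | intermediate
20 | 4β-[1-(2,4,6-trimethoxyphenyl)-3-methylbutyl]-5β-hydroxy-1βH,10βH-guai-11-en-3-one | CC(C)C[C@@H](c1c(OC)cc(OC)cc1OC)[C@@]1(C)C(=O)C[C@H]2[C@]1(O)C[C@H](C(C)=C)CC[C@H]2C | intermediate
21 | 4β-[1-(2,4,6-trimethoxyphenyl)-3-methylbutyl]-1βH,10βH-guaia-5,11-dien-3-one | CC(C)C[C@@H](c1c(OC)cc(OC)cc1OC)[C@@]1(C)C(=O)C[C@H]2C1=C[C@H](C(C)=C)CC[C@H]2C | intermediate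
22 | 4β-[1-(2,4,6-trimethoxyphenyl)-3-methylbutyl]-1βH,10βH-guaia-5,11-dien-3β-ol | CC(C)C[C@@H](c1c(OC)cc(OC)cc1OC)[C@@]1(C)[C@@H](O)C[C@H]2C1=C[C@H](C(C)=C)CC[C@H]2C | intermediate
23 | sodium xanthate of 22 | CC(C)C[C@@H](c1c(OC)cc(OC)cc1OC)[C@@]1(C)[C@@H](OC(=S)[S-])C[C@H]2C1=C[C@H](C(C)=C)CC[C@H]2C.[Na+] | intermediate
24 | S-methyl xanthate of 22 | CC(C)C[C@@H](c1c(OC)cc(OC)cc1OC)[C@@]1(C)[C@@H](OC(=S)SC)C[C@H]2C1=C[C@H](C(C)=C)CC[C@H]2C | intermediate
25 | 4β-[1-(2,4,6-trimethoxyphenyl)-3-methylbutyl]-1βH,10βH-guaia-5,11-diene | CC(C)C[C@@H](c1c(OC)cc(OC)cc1OC)[C@@]1(C)CC[C@H]2C1=C[C@H](C(C)=C)CC[C@H]2C | intermediate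
26 | 4β-[1-(2,4,6-trimethoxyphenyl)-3-methylbutyl]-1βH,10βH-guai-5-en-11-ol | CC(C)C[C@@H](c1c(OC)cc(OC)cc1OC)[C@@]1(C)CC[C@H]2C1=C[C@H](C(C)(C)O)CC[C@H]2C | intermediate
27 | lithium hemiaminal (aryl CH(OLi)NMe2, C11–OLi) | CC(C)C[C@@H](c1c(OC)cc(OC)c(C(O[Li])N(C)C)c1OC)[C@@]1(C)CC[C@H]2C1=C[C@H](C(C)(C)O[Li])CC[C@H]2C | intermediate
28 | tri-O-methyl ether of the target | CC(C)C[C@@H](c1c(OC)c(C=O)c(OC)c(C=O)c1OC)[C@@]1(C)CC[C@H]2C1=C[C@H](C(C)(C)O)CC[C@H]2C | intermediate
29 | CNP0281883.1 (1R,4R,7R,10R,1′R) | CC(C)C[C@@H](c1c(O)c(C=O)c(O)c(C=O)c1O)[C@@]1(C)CC[C@H]2C1=C[C@H](C(C)(C)O)CC[C@H]2C | target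

## Step count

Total step count: 17. Longest linear sequence: 16 (steps 1–7 and 9–17).

## Steps most likely to fail

**Step 9 (Proposed new method).**
- *What may go wrong:*
  - Bond formation at the crowded C4 may be slow, so that β-elimination of the samarium alkoxide back to the enone takes over.
  - Tautomerisation of the methide by a 1,5-hydrogen shift may compete in the same way.
  - Facial discrimination at C1′ may be poor.
- *Fallback (known reactions only):* it sets out from enone 11 and comes back at ketone 21.
  - Isobutylmagnesium bromide 15 is added to commercial 2,4,6-trimethoxybenzaldehyde to give 1-(2,4,6-trimethoxyphenyl)-3-methylbutan-1-ol F1.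
  - In methanol with a trace of acid, F1 gives the benzylic methyl ether F2.
  - Reductive lithiation (lithium 4,4′-di-tert-butylbiphenylide, THF, −78 °C) converts F2 into the benzylic lithium reagent F3.
  - In the presence of LaCl3·2LiCl, F3 adds 1,2 to 11 from the β face and gives the tertiary allylic alcohol F4. The C1′ epimers are separated at this point.
  - Hydroxyl-directed epoxidation (VO(acac)2, t-BuOOH) gives the 4α,5α-epoxy alcohol F5.
  - ZnBr2 then triggers a semipinacol rearrangement in which C1′ migrates from C3 to C4, anti to the breaking C4–O bond and with retention at C1′. This gives the 5α-hydroxy ketone F6 with C1′ β at C4.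
  - The Burgess reagent removes the 5α-hydroxyl by syn elimination. Only C6 offers an α hydrogen for this, so the product is 21.

**Step 6.**
- *What may go wrong:*
  - The C10 radical may close onto the enone carbon C5, with reversal toward the decalin skeleton.
  - Face selectivity in the hydrogen transfer may be insufficient.
- *Fallback:* it sets out from 9 and comes back at 11, with the enone masked during the radical step.
  - Luche reduction (NaBH4, CeCl3·7H2O, MeOH) gives the 3α,10β-diol F7.
  - TBSCl and imidazole silylate only the secondary allylic alcohol, giving the silyl ether F8.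
  - Methyl oxalyl chloride with DMAP gives the tertiary oxalate F9.
  - Bu3SnH with AIBN gives the 10-deoxy silyl ether F10. The radical now has only an unactivated tetrasubstituted alkene beside it, and the α-silyloxy group adds bulk under ring A.
  - TBAF frees the allylic alcohol F11, and MnO2 oxidises it to 11.

**Step 17.**
- *What may go wrong:*
  - Ether cleavage may stall once the ring has become a phenoxide.
  - Thiolate may add to the formyl groups.
  - The hot basic medium may cause degradation.
- *Fallback:* it sets out from 25 and comes back only at the target 29, with the order of the end game changed so that a Lewis acid can be used before any tertiary alcohol exists.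
  - The double lithiation–formylation of step 16 is run on 25 with one equivalent less of n-BuLi. It passes through the lithium hemiaminal F12 to the isopropenyl dialdehyde F13.
  - BCl3 (CH2Cl2, −78 → 0 °C) cleaves the three methyl ethers, each of which is ortho to a chelating formyl group, and gives the isopropenyl triphenol F14.
  - Mukaiyama hydration (Co(acac)2, PhSiH3, O2) of the isopropenyl group is then the last step and gives 29.

## Further compounds

F1 | step 9 | 1-(2,4,6-trimethoxyphenyl)-3-methylbutan-1-ol (racemic) | CC(C)CC(O)c1c(OC)cc(OC)cc1OC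
F2 | step 9 | 2-(1-methoxy-3-methylbutyl)-1,3,5-trimethoxybenzene (racemic) | CC(C)CC(OC)c1c(OC)cc(OC)cc1OC
F3 | step 9 | [1-(2,4,6-trimethoxyphenyl)-3-methylbutyl]lithium | CC(C)CC([Li])c1c(OC)cc(OC)cc1OC
F4 | step 9 | 3β-[1-(2,4,6-trimethoxyphenyl)-3-methylbutyl]-1βH,10βH-guaia-4,11-dien-3α-ol | CC(C)C[C@@H](c1c(OC)cc(OC)cc1OC)[C@@]1(O)C[C@@H]2[C@H](C)CC[C@@H](C(C)=C)CC2=C1C
F5 | step 9 | 4α,5α-epoxide of F4 | CC(C)C[C@@H](c1c(OC)cc(OC)cc1OC)[C@@]1(O)C[C@@H]2[C@H](C)CC[C@@H](C(C)=C)C[C@]23O[C@]13C
F6 | step 9 | 4β-[1-(2,4,6-trimethoxyphenyl)-3-methylbutyl]-5α-hydroxy-1βH,10βH-guai-11-en-3-one | CC(C)C[C@@H](c1c(OC)cc(OC)cc1OC)[C@@]1(C)C(=O)C[C@H]2[C@@]1(O)C[C@H](C(C)=C)CC[C@H]2C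
F7 | step 6 | 1βH-guaia-4,11-diene-3α,10β-diol | CC1=C2C[C@H](C(C)=C)CC[C@](C)(O)[C@H]2C[C@H]1O
F8 | step 6 | 3α-(tert-butyldimethylsilyloxy)-1βH-guaia-4,11-dien-10β-ol | CC1=C2C[C@H](C(C)=C)CC[C@](C)(O)[C@H]2C[C@H]1O[Si](C)(C)C(C)(C)C
F9 | step 6 | methyl oxalate of F8 | CC1=C2C[C@H](C(C)=C)CC[C@](C)(OC(=O)C(=O)OC)[C@H]2C[C@H]1O[Si](C)(C)C(C)(C)C
F10 | step 6 | 3α-(tert-butyldimethylsilyloxy)-1βH,10βH-guaia-4,11-diene | CC1=C2C[C@H](C(C)=C)CC[C@@H](C)[C@H]2C[C@H]1O[Si](C)(C)C(C)(C)C
F11 | step 6 | 1βH,10βH-guaia-4,11-dien-3α-ol | CC1=C2C[C@H](C(C)=C)CC[C@@H](C)[C@H]2C[C@H]1O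
F12 | step 17 | lithium hemiaminal of the isopropenyl series | CC(C)C[C@@H](c1c(OC)cc(OC)c(C(O[Li])N(C)C)c1OC)[C@@]1(C)CC[C@H]2C1=C[C@H](C(C)=C)CC[C@H]2C
F13 | step 17 | isopropenyl dialdehyde, 3,5-diformyl-2,4,6-trimethoxyphenyl analogue of 25 | CC(C)C[C@@H](c1c(OC)c(C=O)c(OC)c(C=O)c1OC)[C@@]1(C)CC[C@H]2C1=C[C@H](C(C)=C)CC[C@H]2C
F14 | step 17 | isopropenyl triphenol, 11,12-dehydro-11-deoxy analogue of the target | CC(C)C[C@@H](c1c(O)c(C=O)c(O)c(C=O)c1O)[C@@]1(C)CC[C@H]2C1=C[C@H](C(C)=C)CC[C@H]2C
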